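## The problem

The target 22 is an acylphloroglucinol: a 2,4,6-trihydroxyphenyl ketone whose unbranched C18 acyl chain (C1 is the carbonyl carbon) carries four alkenes (6Z, 10E, 12Z, 15Z) and one carbinol at C9. No ring has to be built, so the task is chain assembly with control of four alkene geometries and one configuration. C9 (R) is the only stereocentre. Nothing in the molecule can induce it and it can direct nothing else, so it has to come from the chiral pool and be carried through without any bond to it being broken. The C9 hydroxyl sits next to the 10E,12Z-diene; such a dienyl carbinol ionises under acid and then suffers allylic transposition, solvolysis or dehydration. C14 is a doubly allylic methylene that is sensitive to base, radicals and oxygen. The phloroglucinol ring is electron-rich and C-nucleophilic, its phenols are acidic, and the ketone lies between two ortho oxygens. A Friedel–Crafts acylation of the free phenol with a functionalised chain is therefore not credible, and the C1–aryl bond needs an organometallic solution with protecting groups that tolerate it. Those protecting groups must come off either before the dienyl carbinol exists or under conditions it survives. The feature that opens the key step is C14, flanked by the Z-alkenes C12=C13 and C15=C16. It is the retron of a 12,15-skipped diyne whose C13–C14 bond joins a C13 terminal alkyne to a propargylic halide. Because C10=C11 is already E at that stage, one syn-hydrogenation delivers both the conjugated E,Z-diene and the skipped Z,Z-diene.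

## Retrosynthesis

**22 from 21 (no skeletal bond cut).** The 12Z and 15Z alkenes of 22 are traced back to the two alkynes of the unprotected diyne 21. Putting the semihydrogenation last means the acid-labile dienyl carbinol is created in the final flask and meets no further reagent. The neighbouring order (hydrogenate, then deprotect) would expose that carbinol to the acid needed for acetal removal. The precursor 21 has two geometric elements fewer and no doubly allylic methylene. The forward step must deliver four hydrogens and stop.

**21 from 20 (protecting groups).** The four hydroxyls of 21 are masked in 20 as three aryl methoxymethyl ethers and one oxan-2-yl (tetrahydropyranyl) ether. Acetals are chosen throughout because they survive aryllithium, methoxide and carbonate, which aryl silyl ethers of an acidic acylphloroglucinol would not do reliably. The forward step is one acid treatment that must cleave four acetals while C9 is flanked only by an electron-poor enyne.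

**20 from 16 and 17 (C13–C14, the key cut).** Cutting C13–C14 gives the C1–C13 terminal (E)-enyne 16 and commercial 1-bromopent-2-yne 17. The cut removes five carbons and one alkyne with a shelf reagent. The neighbouring cut at C11–C12 would require a volatile skipped C7 alkyne. The forward reaction must give direct substitution at C14 without allene formation or diyne isomerisation, under a base too weak to touch the ketone.

**16 from 15, and 15 from 11 and 14 (C1–aryl).** The terminal alkyne of 16 is masked as the C-silyl compound 15. The C1–aryl bond is cut into the Weinreb amide 11 and the aryllithium 14, which forms by lithiation of 1,3,5-tris(methoxymethoxy)benzene 13, itself made from phloroglucinol 12. This replaces a Friedel–Crafts acylation that the Z-alkene and the acetal could not survive. It asks only that a hindered aryllithium add once to an unhindered amide.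

**11 from 9 and 10, and 9 from 8 (C11–C12 and C10=C11).** The enyne of 11 is cut at C11–C12 into the (E)-alkenyl iodide 9 and ethynyltrimethylsilane 10. The alkene of 9 is cut at C10=C11 back to the aldehyde 8, with C11 supplied by iodoform. Both forward reactions are non-basic or weakly basic, so the α-alkoxy stereocentre C9 of 8 is not put at risk. The aldehyde 8 comes from the alcohol 7, and 7 from the acid 6, by functional-group changes.

**6 from 3 and 4 (C6=C7).** The 6Z alkene is cut into the lactol 3 (C7–C10) and the ylide 5, made in the flask from the commercial phosphonium salt 4 (C1–C6). The neighbouring alkyne–epoxide construction would need an acetylide in the presence of a carboxyl derivative and several protecting-group steps. The Wittig cut instead delivers C1 as a free acid and C10 as a free alcohol in one step. The lactol 3 comes from the lactone 2, and 2 from (R)-3-hydroxy-γ-butyrolactone 1, which supplies C9. The forward step must be Z-selective and must not eliminate the C9 oxygen; for that reason C9 carries an acetal, which cannot migrate to the C10 alkoxide.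

## Roads not taken

**Alternative 1:** The cut is C2–C3. The enolate of allyl 3-oxo-3-[2,4,6-tris(allyloxy)phenyl]propanoate A2 (K2CO3 or NaH in DMF) would be alkylated by the C3–C18 tetraenyl iodide A3 to give the C2-ester A1. Zerovalent palladium would then remove all four allyl groups with decarboxylation, and fluoride would free C9.
- Merits: the aryl ketone arrives without any aryllithium, the phenol protecting groups leave under neutral conditions, and the union is convergent.
- Weak points: A3 must carry the complete tetraene, including the dienyl silyl ether and the C14 methylene, through a slow substitution at an unactivated primary iodide in basic DMF. O-alkylation and double alkylation compete. A3 needs a long synthesis of its own in which all four geometries are fixed before the union. Palladium hydride species in the deallylation can move the skipped alkenes.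
- Comparison: this road is better in that it has no late acid step. The chosen plan sets against it that its polyene is never carried through a reaction after it is formed and that both coupling partners are robust.

**Alternative 2:** The cut is C12=C13. The ylide from (Z)-hex-3-en-1-yltriphenylphosphonium bromide A6 and NaN(SiMe3)2 would condense with the C1–C12 enal A5 to give the tetrakis(silyl) ether A4, and fluoride would finish.
- Merits: there is no hydrogenation and so no over-reduction, the 15Z alkene is bought, and only one step follows the union.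
- Weak points: A5 combines an enolisable aryl ketone with a γ-silyloxy enal whose C9 hydrogen is vinylogously acidic, so the basic ylide threatens the only stereocentre. Z-selectivity with enals is good but not complete, and a 12E isomer would be very hard to remove. The aryl silyl ethers of A5 are base-labile.
- Comparison: in step count after the union this road is at least as good. The chosen plan sets against it that syn-addition of hydrogen to an alkyne can only give the Z-alkene, and that no strong base ever meets the C9 stereocentre next to a carbonyl or an unsaturated acceptor.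

**Alternative 3:** The cut is C11–C12. Pd(PPh3)4 and CuI with an amine would couple the alkenyl iodide A8 with (Z)-hept-4-en-1-yne A9 to give the enyne A7. Semireduction of the single alkyne and fluoride would follow.
- Merits: one coupling replaces the alkyne installation, C-desilylation and propargylation of the chosen plan, the amine base is milder than carbonate, and only one alkyne has to be reduced.
- Weak points: A9 is a volatile skipped enyne that is not a shelf reagent. Its Z-alkene has to be set and kept separately, and its methylene is prone to prototropic shift under amine base. The semireduction must spare three Z-alkenes, which is no easier than in the chosen plan.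
- Comparison: this road is shorter by about two steps and would be preferred if A9 were available in quantity. The chosen plan sets against it commercial 17 and 10, non-volatile intermediates, and one stereospecific event that creates both Z-alkenes of the skipped unit. A close relative of this road is kept as the fallback for the key step.

Key step: step 11

Remark on the chemistry: the acetal carbon of the oxan-2-yl group is formed without control, so compounds 2, 3, 6–9, 11, 15, 16, 18 and 20 are mixtures of two epimers at that carbon; it is removed in step 12 and has no bearing on C9.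

## Route

Step 1
Reactants: 1 (R)-4-hydroxydihydrofuran-2(3H)-one [(R)-3-hydroxy-γ-butyrolactone]
Product: 2 (4R)-4-(oxan-2-yloxy)dihydrofuran-2(3H)-one
Conditions: 3,4-dihydro-2H-pyran, PPTS (cat.), CH2Cl2, rt
Reagents that add atoms: 3,4-dihydro-2H-pyran, C1=COCCC1
Why: Acid-catalysed addition of the alcohol to the enol ether (tetrahydropyranylation) is routine for β-hydroxy lactones. An acetal is used because, unlike a silyl ether, it cannot migrate to the C10 alkoxide released in step 3; the stereocentre comes from 1 and is untouched.

Step 2
Reactants: 2 (4R)-4-(oxan-2-yloxy)dihydrofuran-2(3H)-one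
Product: 3 (4R)-4-(oxan-2-yloxy)oxolan-2-ol (lactol)
Conditions: i-Bu2AlH, CH2Cl2, −78 °C; aq. KNaC4H4O6 work-up
Reagents that add atoms: none
Why: Partial reduction of a γ-lactone with i-Bu2AlH stops at the lactol because the tetrahedral aluminate is stable at −78 °C (standard lactone-to-lactol reduction).

Step 3
Reactants: 3 (4R)-4-(oxan-2-yloxy)oxolan-2-ol; 4 (5-carboxypentyl)triphenylphosphonium bromide
Product: 6 (6Z,9R)-10-hydroxy-9-(oxan-2-yloxy)dec-6-enoic acid, via carboxylate ylide 5 (not isolated)
Conditions: 4, NaN(SiMe3)2, THF, 0 °C; then 3, −78 °C → rt; dilute aq. HCl to pH 4, 0 °C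
Reagents that add atoms: none
Why: Wittig olefination of a lactol through its open hydroxy aldehyde with a salt-free, non-stabilised ylide gives the Z-alkene by kinetic cis-oxaphosphetane formation, as in the classical prostanoid side-chain construction. Excess ylide accounts for the lactol hydroxyl, and C9 takes no part.

Step 4
Reactants: 6 (6Z,9R)-10-hydroxy-9-(oxan-2-yloxy)dec-6-enoic acid
Product: 7 (6Z,9R)-10-hydroxy-N-methoxy-N-methyl-9-(oxan-2-yloxy)dec-6-enamide
Conditions: MeNHOMe·HCl, EDC·HCl, HOBt, N-methylmorpholine, CH2Cl2, 0 °C → rt
Reagents that add atoms: N,O-dimethylhydroxylamine hydrochloride, CNOC.Cl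
Why: Carbodiimide/HOBt amidation gives the Weinreb amide. The hydroxybenzotriazole ester acylates the amine much faster than the primary alcohol, so C10–OH needs no protection.

Step 5
Reactants: 7 (6Z,9R)-10-hydroxy-N-methoxy-N-methyl-9-(oxan-2-yloxy)dec-6-enamide
Product: 8 (6Z,9R)-N-methoxy-N-methyl-10-oxo-9-(oxan-2-yloxy)dec-6-enamide
Conditions: Dess–Martin periodinane, pyridine, CH2Cl2, 0 °C → rt; used at once
Reagents that add atoms: none
Why: Dess–Martin oxidation takes the primary alcohol to the aldehyde under buffered, non-basic conditions, which keeps the acetal and the α-alkoxy stereocentre C9 intact.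

Step 6
Reactants: 8 (6Z,9R)-N-methoxy-N-methyl-10-oxo-9-(oxan-2-yloxy)dec-6-enamide
Product: 9 (6Z,9R,10E)-11-iodo-N-methoxy-N-methyl-9-(oxan-2-yloxy)undeca-6,10-dienamide
Conditions: CrCl2, CHI3, THF–1,4-dioxane, 0 °C → rt
Reagents that add atoms: iodoform, IC(I)I
Why: In the Takai olefination the gem-dichromium species from CHI3 and CrCl2 adds to the aldehyde and eliminates to the (E)-alkenyl iodide. The reagent is non-basic, so C9 is not epimerised, and it leaves the Weinreb amide alone.

Step 7
Reactants: 9 (6Z,9R,10E)-11-iodo-N-methoxy-N-methyl-9-(oxan-2-yloxy)undeca-6,10-dienamide; 10 ethynyltrimethylsilane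
Product: 11 (6Z,9R,10E)-N-methoxy-N-methyl-9-(oxan-2-yloxy)-13-(trimethylsilyl)trideca-6,10-dien-12-ynamide
Conditions: Pd(PPh3)2Cl2 (cat.), CuI (cat.), Et3N, THF, rt
Reagents that add atoms: none
Why: Sonogashira coupling of an alkenyl iodide with a terminal alkyne proceeds at room temperature with retention of the E geometry and forms C11–C12.

Step 8
Reactants: 12 phloroglucinol (benzene-1,3,5-triol)
Product: 13 1,3,5-tris(methoxymethoxy)benzene
Conditions: MOMCl, i-Pr2NEt, CH2Cl2–DMF, 0 °C → rt
Reagents that add atoms: chloromethyl methyl ether, COCCl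
Why: O-Alkylation of the phenols with the chloromethyl ether gives the tris-acetal. These groups direct the lithiation of step 9 and are inert to methoxide and carbonate.

Step 9
Reactants: 13 1,3,5-tris(methoxymethoxy)benzene; 11 (6Z,9R,10E)-N-methoxy-N-methyl-9-(oxan-2-yloxy)-13-(trimethylsilyl)trideca-6,10-dien-12-ynamide
Product: 15 (6Z,9R,10E)-9-(oxan-2-yloxy)-1-[2,4,6-tris(methoxymethoxy)phenyl]-13-(trimethylsilyl)trideca-6,10-dien-12-yn-1-one, via aryllithium 14 (not isolated)
Conditions: 13, n-BuLi, THF, 0 °C; then 11, −78 → 0 °C; H2O quench
Reagents that add atoms: none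
Why: Directed ortho-lithiation between two acetal oxygens gives 14, which adds once to the amide. The chelated tetrahedral intermediate blocks a second addition and collapses to the ketone on quench (Weinreb ketone synthesis); the C-silyl group keeps the alkyne proton away from the base.

Step 10
Reactants: 15 (6Z,9R,10E)-9-(oxan-2-yloxy)-1-[2,4,6-tris(methoxymethoxy)phenyl]-13-(trimethylsilyl)trideca-6,10-dien-12-yn-1-one
Product: 16 (6Z,9R,10E)-9-(oxan-2-yloxy)-1-[2,4,6-tris(methoxymethoxy)phenyl]trideca-6,10-dien-12-yn-1-one
Conditions: K2CO3, MeOH, rt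
Reagents that add atoms: none
Why: Methoxide-mediated protodesilylation of an alkynylsilane is standard. The acetals and the doubly ortho-substituted ketone are inert to these conditions.

Step 11
Reactants: 16 (6Z,9R,10E)-9-(oxan-2-yloxy)-1-[2,4,6-tris(methoxymethoxy)phenyl]trideca-6,10-dien-12-yn-1-one; 17 1-bromopent-2-yne
Product: 20 (6Z,9R,10E)-9-(oxan-2-yloxy)-1-[2,4,6-tris(methoxymethoxy)phenyl]octadeca-6,10-dien-12,15-diyn-1-one, via alkynylcopper 18 (not isolated), via 1-iodopent-2-yne 19 (not isolated)
Conditions: CuI, NaI, K2CO3, degassed DMF, rt, argon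
Reagents that add atoms: none
Why: K2CO3 deprotonates the CuI-complexed terminal alkyne of 16 to the copper acetylide 18, while NaI converts the bromide 17 into the more reactive iodide 19 by halide exchange. The soft acetylide then displaces iodide at the primary propargylic carbon C14 by direct substitution, forming the C13–C14 bond and returning CuI. The closest known reaction type is the copper-mediated coupling of terminal alkynes with propargylic halides under carbonate base, the standard entry to the skipped polyynes of polyunsaturated lipids. No ring is closed and no stereocentre is created; C9 and both existing alkenes are spectators. The step needs substitution at C14 and not at the distal alkyne carbon (which would give an allenyne), no oxidative dimerisation of the enyne, and no prototropic shift of the new 1,4-diyne. The first is secured by the unhindered primary halide and the soft copper nucleophile, the second by excluding oxygen, and the third by the weak, sparingly soluble carbonate at room temperature. The substrate supports this: every oxygen is masked as an acetal that carbonate cannot touch, and the ketone, held between two ortho substituents, is neither enolised nor attacked.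

Step 12
Reactants: 20 (6Z,9R,10E)-9-(oxan-2-yloxy)-1-[2,4,6-tris(methoxymethoxy)phenyl]octadeca-6,10-dien-12,15-diyn-1-one
Product: 21 (6Z,9R,10E)-9-hydroxy-1-(2,4,6-trihydroxyphenyl)octadeca-6,10-dien-12,15-diyn-1-one
Conditions: HCl (1.25 M in MeOH), 0 °C → rt
Reagents that add atoms: none
Why: Acid-catalysed transacetalisation to methanol cleaves the tetrahydropyranyl ether and the three aryl methoxymethyl ethers, the two ortho ones being assisted by hydrogen bonding to the ketone. The skipped diyne is stable to acid, and the C9 carbinol is flanked only by an electron-poor enyne, so it should ionise far less readily than the dienyl carbinol of the target.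

Step 13
Reactants: 21 (6Z,9R,10E)-9-hydroxy-1-(2,4,6-trihydroxyphenyl)octadeca-6,10-dien-12,15-diyn-1-one
Product: 22 (6Z,9R,10E,12Z,15Z)-9-hydroxy-1-(2,4,6-trihydroxyphenyl)octadeca-6,10,12,15-tetraen-1-one
Conditions: H2 (1 atm), Pd/CaCO3 poisoned with Pb(OAc)2, quinoline, EtOAc, rt, stopped after uptake of 2 equiv
Reagents that add atoms: none
Why: In the Lindlar semihydrogenation, syn-delivery of hydrogen on the poisoned palladium surface turns both alkynes into Z-alkenes while the 6Z and 10E alkenes are left alone. Because this is the last step, the acid-labile dienyl carbinol meets no further reagent.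

## Compound list

1 | (R)-4-hydroxydihydrofuran-2(3H)-one | O=C1C[C@@H](O)CO1 | starting material
2 | (4R)-4-(oxan-2-yloxy)dihydrofuran-2(3H)-one | O=C1C[C@@H](OC2CCCCO2)CO1 | intermediate
3 | (4R)-4-(oxan-2-yloxy)oxolan-2-ol | OC1C[C@@H](OC2CCCCO2)CO1 | intermediate
4 | (5-carboxypentyl)triphenylphosphonium bromide | OC(=O)CCCCC[P+](c1ccccc1)(c1ccccc1)c1ccccc1.[Br-] | starting material
5 | sodium 6-(triphenylphosphoranylidene)hexanoate | [Na+].[O-]C(=O)CCCCC=P(c1ccccc1)(c1ccccc1)c1ccccc1 | intermediate (formed in the flask, not isolated)
6 | (6Z,9R)-10-hydroxy-9-(oxan-2-yloxy)dec-6-enoic acid | OC[C@H](OC1CCCCO1)C/C=C\CCCCC(=O)O | intermediate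
7 | (6Z,9R)-10-hydroxy-N-methoxy-N-methyl-9-(oxan-2-yloxy)dec-6-enamide | OC[C@H](OC1CCCCO1)C/C=C\CCCCC(=O)N(C)OC | intermediate
8 | (6Z,9R)-N-methoxy-N-methyl-10-oxo-9-(oxan-2-yloxy)dec-6-enamide | O=C[C@H](OC1CCCCO1)C/C=C\CCCCC(=O)N(C)OC | intermediate
9 | (6Z,9R,10E)-11-iodo-N-methoxy-N-methyl-9-(oxan-2-yloxy)undeca-6,10-dienamide | I/C=C/[C@H](OC1CCCCO1)C/C=C\CCCCC(=O)N(C)OC | intermediate
10 | ethynyltrimethylsilane | C#C[Si](C)(C)C | starting material
11 | (6Z,9R,10E)-N-methoxy-N-methyl-9-(oxan-2-yloxy)-13-(trimethylsilyl)trideca-6,10-dien-12-ynamide | C[Si](C)(C)C#C/C=C/[C@H](OC1CCCCO1)C/C=C\CCCCC(=O)N(C)OC | intermediate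
12 | phloroglucinol (benzene-1,3,5-triol) | Oc1cc(O)cc(O)c1 | starting material
13 | 1,3,5-tris(methoxymethoxy)benzene | COCOc1cc(OCOC)cc(OCOC)c1 | intermediate
14 | [2,4,6-tris(methoxymethoxy)phenyl]lithium | [Li]c1c(OCOC)cc(OCOC)cc1OCOC | intermediate (formed in the flask, not isolated)
15 | (6Z,9R,10E)-9-(oxan-2-yloxy)-1-[2,4,6-tris(methoxymethoxy)phenyl]-13-(trimethylsilyl)trideca-6,10-dien-12-yn-1-one | C[Si](C)(C)C#C/C=C/[C@H](OC1CCCCO1)C/C=C\CCCCC(=O)c1c(OCOC)cc(OCOC)cc1OCOC | intermediate
16 | (6Z,9R,10E)-9-(oxan-2-yloxy)-1-[2,4,6-tris(methoxymethoxy)phenyl]trideca-6,10-dien-12-yn-1-one | C#C/C=C/[C@H](OC1CCCCO1)C/C=C\CCCCC(=O)c1c(OCOC)cc(OCOC)cc1OCOC | intermediate (precursor of the key step)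
17 | 1-bromopent-2-yne | CCC#CCBr | starting material
18 | copper acetylide of 16 | [Cu]C#C/C=C/[C@H](OC1CCCCO1)C/C=C\CCCCC(=O)c1c(OCOC)cc(OCOC)cc1OCOC | intermediate (formed in the flask, not isolated)
19 | 1-iodopent-2-yne | CCC#CCI | intermediate (formed in the flask, not isolated)
20 | (6Z,9R,10E)-9-(oxan-2-yloxy)-1-[2,4,6-tris(methoxymethoxy)phenyl]octadeca-6,10-dien-12,15-diyn-1-one | CCC#CCC#C/C=C/[C@H](OC1CCCCO1)C/C=C\CCCCC(=O)c1c(OCOC)cc(OCOC)cc1OCOC | intermediate (product of the key step)
21 | (6Z,9R,10E)-9-hydroxy-1-(2,4,6-trihydroxyphenyl)octadeca-6,10-dien-12,15-diyn-1-one | CCC#CCC#C/C=C/[C@H](O)C/C=C\CCCCC(=O)c1c(O)cc(O)cc1O | intermediate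
22 | (6Z,9R,10E,12Z,15Z)-9-hydroxy-1-(2,4,6-trihydroxyphenyl)octadeca-6,10,12,15-tetraen-1-one | CC/C=C\C/C=C\C=C\[C@H](O)C/C=C\CCCCC(=O)c1c(O)cc(O)cc1O | target

## Step count and least certain steps

Total step count: 13. Longest linear sequence: 12 steps (steps 1–7 and 9–13 from lactone 1); step 8 is a one-step side branch from phloroglucinol.

**Step 11 (key step).** The likeliest failures are:
- oxidative dimerisation of the terminal enyne if oxygen is not rigorously excluded;
- attack at the distal alkyne carbon of the halide, giving an allenyne;
- sluggish reaction of the less nucleophilic conjugated copper acetylide;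
- prototropic isomerisation of the new 1,4-diyne on long contact with carbonate.

The fallback moves the bond construction to C11–C12 and sets out from 9 and 17. Aryllithium 14 is added to the Weinreb amide 9 to give the aryl ketone iodide F1; halogen–lithium exchange is not expected because the alkenyl anion is less stabilised than the dialkoxyaryl anion. Bromide 17 is coupled with ethynylmagnesium bromide under CuCl catalysis to give hepta-1,4-diyne F2. A Sonogashira coupling of F1 with F2 (Pd(PPh3)4, CuI, Et2NH, THF, rt) comes back to the route at 20.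

**Step 12.** The acid strength needed to cleave the para methoxymethyl ether may be enough to ionise C9, leading to solvolysis, allylic transposition, loss of configuration or alkylation of the free phloroglucinol ring; the opposite failure is incomplete cleavage under conditions that C9 tolerates. The fallback lowers the acid demand by changing the aryl acetal and sets out from 12 and 11:
- Phloroglucinol 12 is converted with 1-chloroethyl ethyl ether and i-Pr2NEt into 1,3,5-tris(1-ethoxyethoxy)benzene F3.
- F3 is lithiated with n-BuLi to the aryllithium F4, which is added to 11 to give the ketone F5.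
- K2CO3 in MeOH gives the terminal enyne F6.
- The coupling of step 11 with 17 gives the diyne F7.
- PPTS in MeOH at room temperature, which suffices for 1-ethoxyethyl and tetrahydropyranyl acetals, comes back to the route at 21.

**Step 13.** Over-reduction of the conjugated diene or of the skipped alkenes, incomplete reduction of the isolated alkyne, and slow or uneven uptake through adsorption of the acidic phenols on the basic support are possible. The polar product would also be hard to separate from close-running dihydro or tetrahydro impurities. The fallback sets out from 21. Silylation with Et3SiOTf and 2,6-lutidine gives the tetrakis(triethylsilyl) ether F8. The same semihydrogenation on this lipophilic substrate, which is easier to monitor and purify, gives the tetraene F9. Bu4NF buffered with AcOH in THF at 0 °C comes back to the route at 22.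

**Step 9.** Slow addition of the doubly ortho-substituted aryllithium to the amide could allow deprotonation α to the amide or attack at silicon to compete. The fallback sets out from 11. Reduction with i-Bu2AlH at −78 °C gives the aldehyde F10, to which 14 adds readily to give the benzylic carbinol F11 as a mixture of C1 epimers. Dess–Martin oxidation comes back to the route at 15.

## Further compounds

F1 | step 11 | (6Z,9R,10E)-11-iodo-9-(oxan-2-yloxy)-1-[2,4,6-tris(methoxymethoxy)phenyl]undeca-6,10-dien-1-one | I/C=C/[C@H](OC1CCCCO1)C/C=C\CCCCC(=O)c1c(OCOC)cc(OCOC)cc1OCOC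
F2 | step 11 | hepta-1,4-diyne | C#CCC#CCC
F3 | step 12 | 1,3,5-tris(1-ethoxyethoxy)benzene | CCOC(C)Oc1cc(OC(C)OCC)cc(OC(C)OCC)c1
F4 | step 12 | [2,4,6-tris(1-ethoxyethoxy)phenyl]lithium | [Li]c1c(OC(C)OCC)cc(OC(C)OCC)cc1OC(C)OCC
F5 | step 12 | (6Z,9R,10E)-9-(oxan-2-yloxy)-1-[2,4,6-tris(1-ethoxyethoxy)phenyl]-13-(trimethylsilyl)trideca-6,10-dien-12-yn-1-one | C[Si](C)(C)C#C/C=C/[C@H](OC1CCCCO1)C/C=C\CCCCC(=O)c1c(OC(C)OCC)cc(OC(C)OCC)cc1OC(C)OCC
F6 | step 12 | (6Z,9R,10E)-9-(oxan-2-yloxy)-1-[2,4,6-tris(1-ethoxyethoxy)phenyl]trideca-6,10-dien-12-yn-1-one | C#C/C=C/[C@H](OC1CCCCO1)C/C=C\CCCCC(=O)c1c(OC(C)OCC)cc(OC(C)OCC)cc1OC(C)OCC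
F7 | step 12 | (6Z,9R,10E)-9-(oxan-2-yloxy)-1-[2,4,6-tris(1-ethoxyethoxy)phenyl]octadeca-6,10-dien-12,15-diyn-1-one | CCC#CCC#C/C=C/[C@H](OC1CCCCO1)C/C=C\CCCCC(=O)c1c(OC(C)OCC)cc(OC(C)OCC)cc1OC(C)OCC
F8 | step 13 | (6Z,9R,10E)-9-(triethylsilyloxy)-1-[2,4,6-tris(triethylsilyloxy)phenyl]octadeca-6,10-dien-12,15-diyn-1-one | CCC#CCC#C/C=C/[C@H](O[Si](CC)(CC)CC)C/C=C\CCCCC(=O)c1c(O[Si](CC)(CC)CC)cc(O[Si](CC)(CC)CC)cc1O[Si](CC)(CC)CC
F9 | step 13 | (6Z,9R,10E,12Z,15Z)-9-(triethylsilyloxy)-1-[2,4,6-tris(triethylsilyloxy)phenyl]octadeca-6,10,12,15-tetraen-1-one | CC/C=C\C/C=C\C=C\[C@H](O[Si](CC)(CC)CC)C/C=C\CCCCC(=O)c1c(O[Si](CC)(CC)CC)cc(O[Si](CC)(CC)CC)cc1O[Si](CC)(CC)CC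
F10 | step 9 | (6Z,9R,10E)-9-(oxan-2-yloxy)-13-(trimethylsilyl)trideca-6,10-dien-12-ynal | C[Si](C)(C)C#C/C=C/[C@H](OC1CCCCO1)C/C=C\CCCCC=O
F11 | step 9 | (6Z,9R,10E)-9-(oxan-2-yloxy)-1-[2,4,6-tris(methoxymethoxy)phenyl]-13-(trimethylsilyl)trideca-6,10-dien-12-yn-1-ol (C1 epimers) | C[Si](C)(C)C#C/C=C/[C@H](OC1CCCCO1)C/C=C\CCCCC(O)c1c(OCOC)cc(OCOC)cc1OCOC
A1 | alternative 1 | allyl 2-[(4Z,7R,8E,10Z,13Z)-7-(tert-butyldimethylsilyloxy)hexadeca-4,8,10,13-tetraen-1-yl]-3-oxo-3-[2,4,6-tris(allyloxy)phenyl]propanoate (C2 epimers) | CC/C=C\C/C=C\C=C\[C@H](O[Si](C)(C)C(C)(C)C)C/C=C\CCCC(C(=O)OCC=C)C(=O)c1c(OCC=C)cc(OCC=C)cc1OCC=C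
A2 | alternative 1 | allyl 3-oxo-3-[2,4,6-tris(allyloxy)phenyl]propanoate | C=CCOC(=O)CC(=O)c1c(OCC=C)cc(OCC=C)cc1OCC=C
A3 | alternative 1 | (4Z,7R,8E,10Z,13Z)-7-(tert-butyldimethylsilyloxy)-1-iodohexadeca-4,8,10,13-tetraene | CC/C=C\C/C=C\C=C\[C@H](O[Si](C)(C)C(C)(C)C)C/C=C\CCCI
A4 | alternative 2 | (6Z,9R,10E,12Z,15Z)-9-(tert-butyldimethylsilyloxy)-1-[2,4,6-tris(tert-butyldimethylsilyloxy)phenyl]octadeca-6,10,12,15-tetraen-1-one | CC/C=C\C/C=C\C=C\[C@H](O[Si](C)(C)C(C)(C)C)C/C=C\CCCCC(=O)c1c(O[Si](C)(C)C(C)(C)C)cc(O[Si](C)(C)C(C)(C)C)cc1O[Si](C)(C)C(C)(C)C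
A5 | alternative 2 | (2E,4R,6Z)-4-(tert-butyldimethylsilyloxy)-12-oxo-12-[2,4,6-tris(tert-butyldimethylsilyloxy)phenyl]dodeca-2,6-dienal | O=C/C=C/[C@H](O[Si](C)(C)C(C)(C)C)C/C=C\CCCCC(=O)c1c(O[Si](C)(C)C(C)(C)C)cc(O[Si](C)(C)C(C)(C)C)cc1O[Si](C)(C)C(C)(C)C
A6 | alternative 2 | (Z)-hex-3-en-1-yltriphenylphosphonium bromide | CC/C=C\CC[P+](c1ccccc1)(c1ccccc1)c1ccccc1.[Br-]
A7 | alternative 3 | (6Z,9R,10E,15Z)-9-(tert-butyldimethylsilyloxy)-1-[2,4,6-tris(tert-butyldimethylsilyloxy)phenyl]octadeca-6,10,15-trien-12-yn-1-one | CC/C=C\CC#C/C=C/[C@H](O[Si](C)(C)C(C)(C)C)C/C=C\CCCCC(=O)c1c(O[Si](C)(C)C(C)(C)C)cc(O[Si](C)(C)C(C)(C)C)cc1O[Si](C)(C)C(C)(C)C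
A8 | alternative 3 | (6Z,9R,10E)-9-(tert-butyldimethylsilyloxy)-11-iodo-1-[2,4,6-tris(tert-butyldimethylsilyloxy)phenyl]undeca-6,10-dien-1-one | I/C=C/[C@H](O[Si](C)(C)C(C)(C)C)C/C=C\CCCCC(=O)c1c(O[Si](C)(C)C(C)(C)C)cc(O[Si](C)(C)C(C)(C)C)cc1O[Si](C)(C)C(C)(C)C
A9 | alternative 3 | (Z)-hept-4-en-1-yne | CC/C=C\CC#C
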